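Both dihydropyran rings are disconnected at O1–C2 and C3–C4. Each ring (O1, C2, C3, C4, C4a, C8a) is read as the heterodiene O=C8a–C4a=C4, an ortho-quinone methide of the acylphloroglucinol ring, plus the two alkene carbons of isobutene, which become C2 and C3. In one thermal operation a 6-methylheptylidene-bridged bis(acylphloroglucinol) that carries a CH2NMe2 group on each C4a and a benzyl ether on each O5 should lose dimethylamine twice and close both pyrans by hetero-Diels–Alder addition. This precursor is built from phloroglucinol by acylation, para-O-benzylation, aldehyde condensation and aminomethylation; hydrogenolysis of the two benzyl ethers then gives the target.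

Key step: step 5

Remark on the chemistry: atoms are numbered as in the chroman of the target (O5 and O7 are the oxygens on C5 and C7); the target has no stereocentre, the chiral compounds 7 and F2 are racemic, and 6-methylheptanal is taken as a purchasable aldehyde.

Step 1
Reactants: 1 phloroglucinol; 2 isobutyryl chloride
Product: 3 2-methyl-1-(2,4,6-trihydroxyphenyl)propan-1-one
Conditions: AlCl3 (3.5 equiv), CH2Cl2/MeNO2, 0 °C to 40 °C; aq HCl work-up
Reagents that add atoms: none
Why: Friedel–Crafts C-acylation of the very electron-rich arene should stop after one acyl group, because the ketone complexed to AlCl3 deactivates the ring toward a second acylation.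

Step 2
Reactants: 3 2-methyl-1-(2,4,6-trihydroxyphenyl)propan-1-one; 4 benzyl bromide
Product: 5 1-[4-(benzyloxy)-2,6-dihydroxyphenyl]-2-methylpropan-1-one
Conditions: 4 (1.0 equiv), K2CO3 (1.1 equiv), DMF, 0 °C to rt
Reagents that add atoms: none
Why: Williamson ether synthesis in which the 4-OH, the most acidic hydroxyl and the only one not hydrogen-bonded to the ketone, should be ionised and benzylated ahead of the two chelated ortho hydroxyls.

Step 3
Reactants: 5 1-[4-(benzyloxy)-2,6-dihydroxyphenyl]-2-methylpropan-1-one (two molecules react); 6 6-methylheptanal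
Product: 8 1,1'-{(6-methylheptane-1,1-diyl)bis[4-(benzyloxy)-2,6-dihydroxybenzene-3,1-diyl]}bis(2-methylpropan-1-one), via benzylic carbinol 7 (not isolated)
Conditions: 5 (3 equiv), 6 (1 equiv, added slowly), p-TsOH·H2O (10 mol %), CH2Cl2, 0 °C to rt; unreacted 5 recovered
Reagents that add atoms: none
Why: Acid-catalysed hydroxyalkylation followed by Friedel–Crafts alkylation (Baeyer-type phenol–aldehyde condensation), in which carbinol 7 ionises to a hydroxyl-stabilised benzylic cation that a second molecule of 5 traps at one of its two equivalent open carbons, while the excess of 5 and the slow addition of 6 disfavour chain growth.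

Step 4
Reactants: 8 1,1'-{(6-methylheptane-1,1-diyl)bis[4-(benzyloxy)-2,6-dihydroxybenzene-3,1-diyl]}bis(2-methylpropan-1-one)
Product: 9 1,1'-{(6-methylheptane-1,1-diyl)bis[4-(benzyloxy)-5-[(dimethylamino)methyl]-2,6-dihydroxybenzene-3,1-diyl]}bis(2-methylpropan-1-one)
Conditions: Me2N=CH2+ I− (2.4 equiv), K2CO3 (2.4 equiv), CH2Cl2, 0 °C to rt
Reagents that add atoms: dimethylmethyleneiminium iodide, C=[N+](C)C.[I-]
Why: Mannich reaction with a preformed iminium ion, in which the single unsubstituted, oxygen-flanked carbon of each ring is the only carbon nucleophile left, so exhaustive aminomethylation should be unambiguous.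

Step 5
Reactants: 9 1,1'-{(6-methylheptane-1,1-diyl)bis[4-(benzyloxy)-5-[(dimethylamino)methyl]-2,6-dihydroxybenzene-3,1-diyl]}bis(2-methylpropan-1-one); 10 isobutene (2-methylpropene, two molecules react)
Product: 12 1,1'-{(6-methylheptane-1,1-diyl)bis[5-(benzyloxy)-7-hydroxy-2,2-dimethyl-3,4-dihydro-2H-chromene-6,8-diyl]}bis(2-methylpropan-1-one), via bis(ortho-quinone methide) 11 (not isolated)
Conditions: 10 (condensed, large excess), PhMe, sealed steel autoclave, 120 °C
Reagents that add atoms: none
Why: On each ring the acidic, ketone-flanked O8a–H transfers its proton to the neighbouring benzylic amine, and on heating the phenoxide expels dimethylamine (E1cB-type 1,4-elimination) to give the heterodiene O=C8a–C4a=C4H2; its para tautomer through O7 cannot cyclise and should return by proton shift, and the two rings need not react at the same moment. The heterodiene, made electron-poor by the C8 ketone, should then add isobutene in an inverse-electron-demand hetero-Diels–Alder reaction, the known path from phenolic Mannich bases and 1,1-disubstituted alkenes to 2,2-disubstituted chromans. Each pyran ring closes by this intermolecular, asynchronous [4+2] annulation, which forms C3–C4 and O1–C2 in one event and restores the aromatic ring. No stereocentre arises, since C2 carries two methyl groups and the bridge carbon keeps two identical aryl groups. Two kinds of regioselectivity are needed: closure through O8a and not O5, which the O5 benzyl ether secures, and bonding of oxygen to the tertiary alkene carbon, which follows from the polarised transition state with positive charge building on the more substituted carbon. The large excess of isobutene in a closed vessel should let cycloaddition outrun self-dimerisation of the quinone methide and re-addition of dimethylamine.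

Step 6
Reactants: 12 1,1'-{(6-methylheptane-1,1-diyl)bis[5-(benzyloxy)-7-hydroxy-2,2-dimethyl-3,4-dihydro-2H-chromene-6,8-diyl]}bis(2-methylpropan-1-one)
Product: 13 1,1'-{(6-methylheptane-1,1-diyl)bis[5,7-dihydroxy-2,2-dimethyl-3,4-dihydro-2H-chromene-6,8-diyl]}bis(2-methylpropan-1-one) (target)
Conditions: H2 (1 atm), 10% Pd/C, EtOAc, rt
Reagents that add atoms: none
Why: Catalytic hydrogenolysis of the two aryl benzyl ethers under neutral conditions should leave the chelated aryl ketones, the chroman rings and the diarylmethine untouched and avoids acid or base that could scramble the bridge.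

Compound list
1 | phloroglucinol (benzene-1,3,5-triol) | Oc1cc(O)cc(O)c1 | starting material
2 | isobutyryl chloride (2-methylpropanoyl chloride) | CC(C)C(=O)Cl | starting material
3 | 2-methyl-1-(2,4,6-trihydroxyphenyl)propan-1-one | CC(C)C(=O)c1c(O)cc(O)cc1O | intermediate
4 | benzyl bromide | BrCc1ccccc1 | starting material
5 | 1-[4-(benzyloxy)-2,6-dihydroxyphenyl]-2-methylpropan-1-one | CC(C)C(=O)c1c(O)cc(OCc2ccccc2)cc1O | intermediate
6 | 6-methylheptanal | CC(C)CCCCC=O | starting material
7 | 1-[4-(benzyloxy)-2,6-dihydroxy-3-(1-hydroxy-6-methylheptyl)phenyl]-2-methylpropan-1-one (racemic benzylic carbinol) | CC(C)CCCCC(O)c1c(O)c(C(=O)C(C)C)c(O)cc1OCc1ccccc1 | intermediate (not isolated)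
8 | 1,1'-{(6-methylheptane-1,1-diyl)bis[4-(benzyloxy)-2,6-dihydroxybenzene-3,1-diyl]}bis(2-methylpropan-1-one) (bridged dimer, one open ring carbon per ring) | CC(C)CCCCC(c1c(OCc2ccccc2)cc(O)c(C(=O)C(C)C)c1O)c1c(OCc2ccccc2)cc(O)c(C(=O)C(C)C)c1O | intermediate
9 | 1,1'-{(6-methylheptane-1,1-diyl)bis[4-(benzyloxy)-5-[(dimethylamino)methyl]-2,6-dihydroxybenzene-3,1-diyl]}bis(2-methylpropan-1-one) (bis-Mannich base, key-step precursor) | CC(C)CCCCC(c1c(OCc2ccccc2)c(CN(C)C)c(O)c(C(=O)C(C)C)c1O)c1c(OCc2ccccc2)c(CN(C)C)c(O)c(C(=O)C(C)C)c1O | intermediate
10 | isobutene (2-methylpropene) | CC(C)=C | starting material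
11 | 4,4'-(6-methylheptane-1,1-diyl)bis[5-(benzyloxy)-3-hydroxy-6-methylidene-2-(2-methylpropanoyl)cyclohexa-2,4-dien-1-one] (bis(ortho-quinone methide)) | CC(C)CCCCC(C1=C(OCc2ccccc2)C(=C)C(=O)C(C(=O)C(C)C)=C1O)C1=C(OCc2ccccc2)C(=C)C(=O)C(C(=O)C(C)C)=C1O | intermediate (not isolated)
12 | 1,1'-{(6-methylheptane-1,1-diyl)bis[5-(benzyloxy)-7-hydroxy-2,2-dimethyl-3,4-dihydro-2H-chromene-6,8-diyl]}bis(2-methylpropan-1-one) (5,5'-di-O-benzyl ether of the target) | CC(C)CCCCC(c1c(OCc2ccccc2)c2CCC(C)(C)Oc2c(C(=O)C(C)C)c1O)c1c(OCc2ccccc2)c2CCC(C)(C)Oc2c(C(=O)C(C)C)c1O | intermediate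
13 | 1,1'-{(6-methylheptane-1,1-diyl)bis[5,7-dihydroxy-2,2-dimethyl-3,4-dihydro-2H-chromene-6,8-diyl]}bis(2-methylpropan-1-one) | CC(C)CCCCC(c1c(O)c2c(c(C(=O)C(C)C)c1O)OC(C)(C)CC2)c1c(O)c2c(c(C(=O)C(C)C)c1O)OC(C)(C)CC2 | target

Total step count: 6
Longest linear sequence: 6 steps (1 → 3 → 5 → 8 → 9 → 12 → 13)

Steps most likely to fail

Step 5. Amine loss may stall on one ring, the quinone methide may dimerise or take dimethylamine back, and the hot, amine-containing medium may cleave the bridge by a retro-Friedel–Crafts process through the free O7 hydroxyl. The fallback builds the pyran by electrophilic prenylation and hydroalkoxylation instead of cycloaddition. It sets out from 8, so step 4 is skipped. Friedel–Crafts C-prenylation of the open carbon of each ring with 2-methylbut-3-en-2-ol and BF3·OEt2 in 1,4-dioxane at rt should give the bis(3-methylbut-2-enyl) dimer F1. Mild acid (p-TsOH·H2O, PhMe, 50 °C) should then add O8a–H across the prenyl double bond in the Markovnikov sense; O5 is blocked, so only the 2,2-dimethylchroman can form. The fallback comes back to the route at 12.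

Step 3. The dimer keeps one open carbon per ring and may grow to trimers and higher oligomers, and the enolisable aldehyde may self-condense under acid. The fallback forms the two aryl–carbon bonds one at a time under non-acidic conditions. It sets out from 5. A three-component Betti (phenolic Mannich) reaction of 5, 6 and morpholine (1:1:1, EtOH, rt) should give the aminoalkylphenol 1-[4-(benzyloxy)-2,6-dihydroxy-3-[6-methyl-1-(morpholin-4-yl)heptyl]phenyl]-2-methylpropan-1-one F2. Heating F2 with a further 2 equiv of 5 in PhMe at 90 °C should expel morpholine to the alkylidene ortho-quinone methide, which the second phenol traps through carbon in a conjugate addition. The fallback comes back to the route at 8.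

Step 2. Alkylation may run on to the dibenzyl ether or take place at ring carbon, which lowers the supply of 5. The fallback replaces selective mono-alkylation by over-protection and chelation-directed deprotection. It sets out from 3. Benzylation with 4 (2.2 equiv) and K2CO3 in DMF should stop at 1-[2,4-bis(benzyloxy)-6-hydroxyphenyl]-2-methylpropan-1-one F3, because the last chelated hydroxyl resists alkylation. MgBr2·OEt2 in PhMe/Et2O at reflux should then cleave only the benzyl ether ortho to the ketone, through a magnesium chelate. The fallback comes back to the route at 5.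

Further compounds
F1 | step 5 | 1,1'-{(6-methylheptane-1,1-diyl)bis[4-(benzyloxy)-2,6-dihydroxy-5-(3-methylbut-2-en-1-yl)benzene-3,1-diyl]}bis(2-methylpropan-1-one) | CC(C)CCCCC(c1c(OCc2ccccc2)c(CC=C(C)C)c(O)c(C(=O)C(C)C)c1O)c1c(OCc2ccccc2)c(CC=C(C)C)c(O)c(C(=O)C(C)C)c1O
F2 | step 3 | 1-[4-(benzyloxy)-2,6-dihydroxy-3-[6-methyl-1-(morpholin-4-yl)heptyl]phenyl]-2-methylpropan-1-one (racemic) | CC(C)CCCCC(N1CCOCC1)c1c(O)c(C(=O)C(C)C)c(O)cc1OCc1ccccc1
F3 | step 2 | 1-[2,4-bis(benzyloxy)-6-hydroxyphenyl]-2-methylpropan-1-one | CC(C)C(=O)c1c(O)cc(OCc2ccccc2)cc1OCc1ccccc1
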